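The eight-membered ring is cut on both sides of its C8(OAc)–C9(side chain) pair (cycloocta[c]furan locants), which lies between C7H2 and C9a of the butenolide ring. These two carbons are the alkene of an (E)-alkenylboron ate complex made from (R)-β-citronellene. In one palladium-catalysed conjunctive coupling the homoallyl group shifts from boron to C8 while C9 is joined to C3 of a 3-bromo-4-vinylbutenolide, anti across the alkene. Three fragments, both C–C bonds, both stereocentres and the C8 oxygen (as C–B) therefore arrive together. The precursor is an acyclic lithium borate; ring-closing metathesis and cyclopropanation of the new cis-alkene finish the tricycle.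

Key step: step 8

Assumption: the (Rp,Rp) enantiomer of the Mandyphos ligand is taken to send palladium to the alkene face of 15 that leads to (5R,6S)-16; should a test run show the opposite sense, the (Sp,Sp) ligand replaces it and nothing else changes.

Remark on locants: in 16–18 the dodecadienyl chain is numbered from its vinyl end (C4 = CH2 beside the carbinol carbon C5, C6 carries the butenolide, C7 the side-chain methyl). In 19 and 20 cycloocta[c]furan locants are used (C1 lactone C=O, C3a/C9a butenolide alkene, C8 the OAc carbon, C9 the side-chain carbon).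

Step 1
Reactants: 1 (S)-4-benzyloxazolidin-2-one; 2 (E)-but-2-enoyl chloride
Product: 3 (S)-4-benzyl-3-[(E)-but-2-enoyl]oxazolidin-2-one
Conditions: n-BuLi, THF, −78 °C; then 2, −78 → 0 °C
Reagents that add atoms: none
Why: N-acylation of the lithiated oxazolidinone by the acid chloride (Evans imide formation), with no stereocentre touched.

Step 2
Reactants: 3 (S)-4-benzyl-3-[(E)-but-2-enoyl]oxazolidin-2-one
Product: 4 (S)-4-benzyl-3-[(S)-2-methylbut-3-enoyl]oxazolidin-2-one
Conditions: NaN(SiMe3)2, THF, −78 °C; MeI, −78 → −40 °C
Reagents that add atoms: methyl iodide, CI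
Why: Evans deconjugative alkylation: γ-deprotonation gives the chelated (Z)-dienolate, which should take up methyl iodide at the α-carbon on the face opposite the benzyl group, setting the (S) methyl-bearing centre (the later C6) beside a terminal vinyl group.

Step 3
Reactants: 4 (S)-4-benzyl-3-[(S)-2-methylbut-3-enoyl]oxazolidin-2-one
Product: 5 (S)-2-methylbut-3-en-1-ol
Conditions: LiBH4, H2O (1 equiv), Et2O, 0 °C; the volatile alcohol is kept in solution
Reagents that add atoms: none
Why: Reductive cleavage of the imide by LiBH4 should release the primary alcohol without touching the α-stereocentre or the alkene and return the auxiliary.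

Step 4
Reactants: 5 (S)-2-methylbut-3-en-1-ol
Product: 6 (S)-4-iodo-3-methylbut-1-ene
Conditions: PPh3, I2, imidazole, CH2Cl2, 0 °C → rt
Reagents that add atoms: iodine, II
Why: Appel-type iodination of a primary alcohol by SN2 displacement at CH2, which leaves the neighbouring stereocentre untouched.

Step 5
Reactants: 7 acenaphthylene-1,2-dione
Product: 8 cis-1,2-dimethyl-1,2-dihydroacenaphthylene-1,2-diol (mac diol)
Conditions: MeMgBr (3 equiv), THF, 0 °C → rt; aq. NH4Cl; crystallisation
Reagents that add atoms: methylmagnesium bromide, C[Mg]Br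
Why: Twofold Grignard addition to the 1,2-dione gives the tertiary diol, and the cis isomer, the only one that can bridge one boron atom, is taken by crystallisation.

Step 6
Reactants: 9 (R)-3,7-dimethylocta-1,6-diene ((R)-β-citronellene); 8 mac diol
Product: 11 [(1E,3R)-3,7-dimethylocta-1,6-dien-1-yl]boronic acid mac ester (cyclic ester of diol 8), via catechol alkenylboronate 10 (not isolated)
Conditions: ClB(O2C6H4), Pd2(dba)3 (2.5 mol%), (3,5-tBu2C6H3)2PtBu (6 mol%), LiOTf, Cy2NMe, PhCF3, 70 °C; then 8, Et3N, rt
Reagents that add atoms: B-chlorocatecholborane, ClB1Oc2ccccc2O1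
Why: Boryl-Heck reaction: the boryl–palladium species formed from zerovalent palladium and the B–Cl bond adds across the monosubstituted alkene with boron on the terminal carbon, β-hydride elimination gives the (E)-alkenyl catechol boronate 10, and exchange with diol 8 gives the mac ester, while the trisubstituted alkene and the C3 stereocentre are not touched.

Step 7
Reactants: 12 3,4-dibromofuran-2(5H)-one
Product: 13 3-bromo-4-ethenylfuran-2(5H)-one
Conditions: Bu3SnCH=CH2 (1.05 equiv), PdCl2(PhCN)2 (5 mol%), AsPh3 (10 mol%), NMP, rt; used promptly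
Reagents that add atoms: tributyl(vinyl)stannane, C=C[Sn](CCCC)(CCCC)CCCC
Why: Stille coupling in which oxidative addition should occur at the more electrophilic β-bromide (C4) of the vinylogous acyl bromide, so that the α-bromide (C3) is kept for step 8.

Step 8
Reactants: 6 (S)-4-iodo-3-methylbut-1-ene; 11 (E)-alkenylboronic acid mac ester; 13 3-bromo-4-ethenylfuran-2(5H)-one
Product: 17 3-[(3R,5R,6S,7R)-5-hydroxy-3,7,11-trimethyldodeca-1,10-dien-6-yl]-4-ethenylfuran-2(5H)-one, via alkyllithium 14 (not isolated), via lithium borate 15 (not isolated), via boronic ester 16 (not isolated)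
Conditions: 6, t-BuLi (2 equiv), Et2O, −78 °C; 11, −78 °C → rt; solvent changed to THF; Pd(OAc)2 (3 mol%), (Rp,Rp)-Mandyphos [a 1,1'-bis(diarylphosphino)-2,2'-bis(α-(dimethylamino)benzyl)ferrocene, aryl = 4-methoxy-3,5-dimethylphenyl] (3.6 mol%), NaOTf, 13, 60 °C; then NaBO3·4H2O, THF/H2O, rt; 17 is acetylated without delay
Reagents that add atoms: sodium perborate, [Na+].[Na+].O[B-]1(O)OO[B-](O)(O)OO1
Why: t-BuLi turns 6 into alkyllithium 14, which adds to boron of 11 to give borate 15; zerovalent palladium inserts into the C3–Br bond of 13, triflate takes the place of bromide, and the cationic alkenylpalladium binds the alkene of 15 and induces a 1,2-shift of the homoallyl group from boron to C5 anti to palladium (new C4–C5 bond, the later C7–C8), after which reductive elimination joins C6 to C3 of the furanone (the later C9–C9a) and perborate turns C–B into C–OH with retention. The closest known reaction is the palladium/Mandyphos conjunctive cross-coupling of β-substituted alkenyl B(mac) ate complexes with C(sp2) halides and triflates. No ring is closed in this step. C5 and C6 arise together: their relative configuration follows stereospecifically from the (E) geometry of 11 and the anti addition, and the absolute sense (5R,6S) is set by the chiral ligand, with the allylic C7 centre only a minor substrate bias. The step needs the metalate shift to beat direct Suzuki–Miyaura transfer of the alkenyl group and β-hydride loss, which the hindered mac diol on boron and the chelating bisphosphine are expected to secure, and it needs oxidative addition only at the alkenyl bromide, the sole carbon–halogen bond present.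

Step 9
Reactants: 17 hydroxy butenolide
Product: 18 (3R,5R,6S,7R)-6-(4-ethenyl-2-oxo-2,5-dihydrofuran-3-yl)-3,7,11-trimethyldodeca-1,10-dien-5-yl acetate
Conditions: Ac2O, pyridine, DMAP (cat.), CH2Cl2, 0 °C → rt
Reagents that add atoms: acetic anhydride, CC(=O)OC(C)=O
Why: DMAP-catalysed acylation of the secondary alcohol with retention at C5, which also removes the free hydroxyl that could translactonise onto the butenolide.

Step 10
Reactants: 18 triene acetate
Product: 19 (4Z,6R,8R,9S)-6-methyl-9-[(2R)-6-methylhept-5-en-2-yl]-1-oxo-1,3,6,7,8,9-hexahydrocycloocta[c]furan-8-yl acetate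
Conditions: second-generation Grubbs catalyst RuCl2(=CHPh)(H2IMes)(PCy3) (10 mol%), CH2Cl2 (2 mM), 40 °C
Reagents that add atoms: none
Why: Ring-closing metathesis in which the butenolide double bond holds the vinyl group and the pentenyl arm cis, as an ortho-disubstituted arene would, the ruthenium carbene forms at the monosubstituted alkene and closes the eight-membered ring to the necessarily (Z) diene with loss of ethene, and the trisubstituted side-chain alkene should react far more slowly.

Step 11
Reactants: 19 bicyclic diene acetate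
Product: 20 target CNP0018922.1, (4S,5S,6R,8R,9S)-4,5-methano-6-methyl-9-[(2R)-6-methylhept-5-en-2-yl]-1-oxo-1,3,4,5,6,7,8,9-octahydrocycloocta[c]furan-8-yl acetate
Conditions: CH2N2 (excess, Et2O), Pd(OAc)2 (5 mol%), Et2O/CH2Cl2, 0 °C
Reagents that add atoms: diazomethane, C=[N+]=[N-]
Why: Palladium-catalysed methylene transfer from diazomethane should go to the cis-disubstituted conjugated C4=C5 bond and leave the trisubstituted side-chain alkene and the tetrasubstituted butenolide alkene alone; syn addition to the (Z) alkene gives the cis-fused cyclopropane, and attack from the periphery of the ring, anti to C7 in the conformer that keeps the C6–H bond in the alkene plane (allylic 1,3-strain), places the new CH2 trans to the C6 methyl group as in the target.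

Compound list
1 | (S)-4-benzyloxazolidin-2-one | O=C1N[C@@H](Cc2ccccc2)CO1 | starting material
2 | (E)-but-2-enoyl chloride (crotonyl chloride) | C/C=C/C(Cl)=O | starting material
3 | (S)-4-benzyl-3-[(E)-but-2-enoyl]oxazolidin-2-one | C/C=C/C(=O)N1[C@@H](Cc2ccccc2)COC1=O | intermediate
4 | (S)-4-benzyl-3-[(S)-2-methylbut-3-enoyl]oxazolidin-2-one | C=C[C@H](C)C(=O)N1[C@@H](Cc2ccccc2)COC1=O | intermediate
5 | (S)-2-methylbut-3-en-1-ol | C=C[C@H](C)CO | intermediate
6 | (S)-4-iodo-3-methylbut-1-ene | C=C[C@H](C)CI | intermediate
7 | acenaphthylene-1,2-dione (acenaphthenequinone) | O=C1C(=O)c2cccc3cccc1c23 | starting material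
8 | cis-(1R,2S)-1,2-dimethyl-1,2-dihydroacenaphthylene-1,2-diol (meso; mac diol) | C[C@]1(O)[C@@](C)(O)c2cccc3cccc1c23 | intermediate
9 | (R)-3,7-dimethylocta-1,6-diene ((R)-β-citronellene) | C=C[C@H](C)CCC=C(C)C | starting material
10 | 2-[(1E,3R)-3,7-dimethylocta-1,6-dien-1-yl]-1,3,2-benzodioxaborole | CC(C)=CCC[C@@H](C)/C=C/B1Oc2ccccc2O1 | intermediate
11 | [(1E,3R)-3,7-dimethylocta-1,6-dien-1-yl]boronic acid cis-1,2-dimethylacenaphthene-1,2-diyl (mac) ester | CC(C)=CCC[C@@H](C)/C=C/B1O[C@@]2(C)c3cccc4cccc(c34)[C@@]2(C)O1 | intermediate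
12 | 3,4-dibromofuran-2(5H)-one | BrC1=C(Br)C(=O)OC1 | starting material
13 | 3-bromo-4-ethenylfuran-2(5H)-one | C=CC1=C(Br)C(=O)OC1 | intermediate
14 | [(2R)-2-methylbut-3-en-1-yl]lithium | [Li]C[C@@H](C)C=C | intermediate
15 | lithium [(2R)-2-methylbut-3-en-1-yl][(1E,3R)-3,7-dimethylocta-1,6-dien-1-yl]borate of diol 8 (ate complex) | [Li+].C=C[C@H](C)C[B-]1(/C=C/[C@H](C)CCC=C(C)C)O[C@@]2(C)c3cccc4cccc(c34)[C@@]2(C)O1 | intermediate
16 | 3-[(3R,5R,6S,7R)-3,7,11-trimethyl-5-boryldodeca-1,10-dien-6-yl]-4-ethenylfuran-2(5H)-one, boron on C5 as its mac ester | C=C[C@H](C)C[C@@H](B1O[C@@]2(C)c3cccc4cccc(c34)[C@@]2(C)O1)[C@@H]([C@H](C)CCC=C(C)C)C1=C(C=C)COC1=O | intermediate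
17 | 3-[(3R,5R,6S,7R)-5-hydroxy-3,7,11-trimethyldodeca-1,10-dien-6-yl]-4-ethenylfuran-2(5H)-one | C=C[C@H](C)C[C@@H](O)[C@@H]([C@H](C)CCC=C(C)C)C1=C(C=C)COC1=O | intermediate
18 | (3R,5R,6S,7R)-6-(4-ethenyl-2-oxo-2,5-dihydrofuran-3-yl)-3,7,11-trimethyldodeca-1,10-dien-5-yl acetate | C=C[C@H](C)C[C@@H](OC(C)=O)[C@@H]([C@H](C)CCC=C(C)C)C1=C(C=C)COC1=O | intermediate
19 | (4Z,6R,8R,9S)-6-methyl-9-[(2R)-6-methylhept-5-en-2-yl]-1-oxo-1,3,6,7,8,9-hexahydrocycloocta[c]furan-8-yl acetate | CC(=O)O[C@@H]1C[C@@H](C)/C=C\C2=C(C(=O)OC2)[C@@H]1[C@H](C)CCC=C(C)C | intermediate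
20 | CNP0018922.1, (4S,5S,6R,8R,9S)-4,5-methano-6-methyl-9-[(2R)-6-methylhept-5-en-2-yl]-1-oxo-1,3,4,5,6,7,8,9-octahydrocycloocta[c]furan-8-yl acetate | CC(=O)O[C@@H]1C[C@@H](C)[C@@H]2C[C@@H]2C2=C(C(=O)OC2)[C@@H]1[C@H](C)CCC=C(C)C | target

Total step count: 11. Longest linear sequence: 8 steps (steps 1, 2, 3, 4, 8, 9, 10, 11).

Steps most likely to fail

Step 8. The alkenyl group may pass directly from boron to palladium (the Suzuki–Miyaura path), or the alkylpalladium intermediate may lose a β-hydride before reductive elimination. The vinyl group of dienyl bromide 13 may insert into palladium–carbon bonds or polymerise. The basic oxidation may translactonise the free hydroxy butenolide, and facial control by the ligand may be eroded by the allylic stereocentre. The fallback sets out from 6 and 11 and comes back at 18; it moves the union to a bromide that carries no diene and adds the vinyl group afterwards, so it answers the failure modes tied to 13 and not a failure of the metalate shift itself. Commercial 4-methoxyfuran-2(5H)-one is brominated with NBS to 3-bromo-4-methoxyfuran-2(5H)-one F1. Borate 15, formed from 6 and 11 as before, is coupled with F1 under the same palladium catalysis and oxidised in the flask to 3-[(3R,5R,6S,7R)-5-hydroxy-3,7,11-trimethyldodeca-1,10-dien-6-yl]-4-methoxyfuran-2(5H)-one F2. Acetylation (Ac2O, pyridine, DMAP) gives (3R,5R,6S,7R)-6-(4-methoxy-2-oxo-2,5-dihydrofuran-3-yl)-3,7,11-trimethyldodeca-1,10-dien-5-yl acetate F3. LiCl in DMF at 100 °C removes the O-methyl group to give the tetronic acid (3R,5R,6S,7R)-6-(4-hydroxy-2-oxo-2,5-dihydrofuran-3-yl)-3,7,11-trimethyldodeca-1,10-dien-5-yl acetate F4. Tf2O and iPr2NEt at −78 °C give the enol triflate (3R,5R,6S,7R)-6-[2-oxo-4-(trifluoromethylsulfonyloxy)-2,5-dihydrofuran-3-yl]-3,7,11-trimethyldodeca-1,10-dien-5-yl acetate F5. Stille coupling of F5 with tributyl(vinyl)stannane (Pd(PPh3)4, LiCl, THF, 60 °C) gives 18.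

Step 11. Methylene transfer may be slow on the conjugated, hindered cis-alkene, so that diazomethane adds to the dienoate as a 1,3-dipole, or both faces of the flexible eight-membered ring may be attacked. The fallback sets out from 19 and comes back at 20; it replaces carbene transfer by a Michael-initiated ring closure. Dimethylsulfoxonium methylide (Me3S(O)I, NaH (1 equiv), DMSO/THF, 0 °C → rt) should add 1,6 to the dienoate at C5, anti to the C6 methyl group, and the resulting dienolate should close at C4 with loss of DMSO to the cis-fused cyclopropane, while the side-chain alkene is inert to the nucleophilic ylide. No new compound is formed on the way.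

Step 10. Cross-metathesis may give oligomers at any practical concentration, the carbene may close onto the side-chain alkene with loss of isobutene, or the vinylbutenolide diene may undergo an intramolecular Diels–Alder reaction with the pendant alkene on heating. The fallback sets out from 6 and 11 and comes back at 19; it closes the ring by a Heck reaction instead of metathesis. The material is taken through the first fallback as far as tetronic acid F4, which is converted with (COBr)2 and catalytic DMF in CH2Cl2 into the 4-bromobutenolide (3R,5R,6S,7R)-6-(4-bromo-2-oxo-2,5-dihydrofuran-3-yl)-3,7,11-trimethyldodeca-1,10-dien-5-yl acetate F6. Under ligand-free phase-transfer conditions (Pd(OAc)2, Bu4NCl, KOAc, DMF, 80 °C) the alkenylpalladium should attack the terminal carbon of the pendant vinyl group (8-endo) and lose a β-hydride toward the new ring CH2 to give diene 19. Seven-membered exo closure is the competing path.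

Further compounds
F1 | step 8 | 3-bromo-4-methoxyfuran-2(5H)-one | COC1=C(Br)C(=O)OC1
F2 | step 8 | 3-[(3R,5R,6S,7R)-5-hydroxy-3,7,11-trimethyldodeca-1,10-dien-6-yl]-4-methoxyfuran-2(5H)-one | C=C[C@H](C)C[C@@H](O)[C@@H]([C@H](C)CCC=C(C)C)C1=C(OC)COC1=O
F3 | step 8 | (3R,5R,6S,7R)-6-(4-methoxy-2-oxo-2,5-dihydrofuran-3-yl)-3,7,11-trimethyldodeca-1,10-dien-5-yl acetate | C=C[C@H](C)C[C@@H](OC(C)=O)[C@@H]([C@H](C)CCC=C(C)C)C1=C(OC)COC1=O
F4 | step 8 | (3R,5R,6S,7R)-6-(4-hydroxy-2-oxo-2,5-dihydrofuran-3-yl)-3,7,11-trimethyldodeca-1,10-dien-5-yl acetate | C=C[C@H](C)C[C@@H](OC(C)=O)[C@@H]([C@H](C)CCC=C(C)C)C1=C(O)COC1=O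
F5 | step 8 | (3R,5R,6S,7R)-6-[2-oxo-4-(trifluoromethylsulfonyloxy)-2,5-dihydrofuran-3-yl]-3,7,11-trimethyldodeca-1,10-dien-5-yl acetate | C=C[C@H](C)C[C@@H](OC(C)=O)[C@@H]([C@H](C)CCC=C(C)C)C1=C(OS(=O)(=O)C(F)(F)F)COC1=O
F6 | step 10 | (3R,5R,6S,7R)-6-(4-bromo-2-oxo-2,5-dihydrofuran-3-yl)-3,7,11-trimethyldodeca-1,10-dien-5-yl acetate | C=C[C@H](C)C[C@@H](OC(C)=O)[C@@H]([C@H](C)CCC=C(C)C)C1=C(Br)COC1=O
F0 | step 11 | none | none
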